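## Structural features

The target is an achiral phlorotannin with four benzene rings and seven free phenolic hydroxyls. Rings C and D form a dibenzofuran, ring C is also fused through a 1,4-dioxin to ring B, and ring A (3,5-dihydroxyphenyl) hangs on ring B through a diaryl ether. Locants used below: the C/D unit carries dibenzofuran numbers (C1 and C9 flank the bay). Ring B is numbered B1 (ring A ether oxygen), B2 (OH), B3 (H), B4 (OH), B5 and B6 (dioxin oxygens, bonded to dibenzofuran C1 and C2 respectively).

There is no stereocentre, so every problem is one of regiochemistry and hindered C–O bonds. Ring B is penta-oxygenated; without the dioxin it is a symmetric 4,6-dioxygenated pyrogallol, with its central oxygen and one outer oxygen in the dioxin and the other outer oxygen carrying ring A. Ring C has three contiguous oxygens (C1, C2 in the dioxin, C3 as hydroxyl) and the furan oxygen, so the dioxin must use the right pair and the furan must close on the right side. The free polyphenol is easily oxidised in air (hydroquinone- and phloroglucinol-type rings), so all hydroxyls are best carried as ethers until the last step; the aryl–O–aryl bonds are robust.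

The hardest bond for classical methods is the ring A ether at B1, a carbon flanked by the oxygenated carbons B2 and B6. The key step sidesteps it: ring A has a 1,3,5-trioxygenation pattern, which is exactly what a vinylketene–ynol ether benzannulation delivers, so the B1 oxygen can be carried as a linear ethynyl ether and ring A built on it.

## Logic of the disconnections

**29 ⇒ 28.** Six O–alkyl bonds are cut (five O–CH3, one O–C2H5). This postpones the oxidation-prone polyphenol to the final step. The forward step must cleave alkyl ethers without touching the diaryl ether, dioxin or furan.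

**28 ⇒ 19 + 23.** Three C–C bonds of ring A are cut: the two bonds flanking the hydroxyl carbon, and the bond between the aryloxy carbon and the CH that lies towards the ethoxy carbon. This removes a whole ring and replaces a hindered diaryl ether coupling by an O–C(sp) bond. The forward step must place hydroxyl, aryloxy and ethoxy groups mutually meta.

**19 ⇒ 16 ⇒ 14 + 15.** The O–C(sp) bond is traced to a dichlorovinyl ether and then to the phenol. A small, linear two-carbon electrophile is insensitive to the two ortho substituents of B1. The forward steps need a clean elimination/chlorine–lithium exchange at low temperature, and 19 must be used at once because aryl ethynyl ethers hydrate and oligomerise.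

**23 ⇒ 20 + 21.** Two C–C bonds of the four-membered ring are cut ([2+2] of ketene and an ynol ether). The demand is trapping of a short-lived ketene by the alkyne.

**14 ⇒ 13.** The dioxin C–O bond at dibenzofuran C1 is cut. In 13 the two hydroxyls of ring B are equivalent by symmetry, so either closes to the same product and the other is left free exactly where ring A is needed, with no protecting group on ring B. The forward step needs an intramolecular etherification of a hindered aryl chloride.

**13 ⇒ 11 ⇒ 8 + 10.** The two ring B hydroxyls are traced to formyl groups (Dakin), and the B6–O bond is cut. The formyl groups activate the fluorine-bearing carbon for substitution and are then converted to the hydroxyls. Because 10 is symmetric, only one ether can form. The demand is a substitution that makes an ether with four ortho substituents.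

**10 ⇒ 9.** Two C–CHO bonds are cut; both formylations must go ortho to fluorine.

**8 ⇒ 7.** The C9a–C9b biaryl bond is cut. The bromine in 7 fixes the side of ring C on which the furan closes, and the aryloxy ring is symmetric, so no isomer is possible. The forward step must insert into C–Br and leave the neighbouring C–Cl for the later dioxin closure.

**7 ⇒ 5 + 6.** The ring D–O bond is cut. The coupling must tolerate aryl bromide and chloride, which rules out a halide-based Ullmann coupling and points to a boronic acid.

**5 ⇒ 3 ⇒ 2 ⇒ 1.** The furan oxygen is traced to a formyl group (Dakin), the silyl ether to the phenol, and the bromine to a C–H. In 1 chlorine already sits next to the future dioxin oxygen, and bromination is steered para to methoxy, next to chlorine. The halogen pattern of ring C is thus set on a monocyclic compound by substituent effects alone.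

## Other disconnections considered

**Alternative 1:** The cut is the C9a–C9b bond of the fully assembled, per-methylated skeleton.
- **Forward step:** zerovalent palladium (from Pd(OAc)2 and PCy3, with K2CO3 and pivalic acid) inserts into the ring C C–Br bond of A2. A carboxylate-assisted metalation of an ortho C–H of the neighbouring 3,5-dimethoxyphenoxy group and reductive elimination then give the hepta-O-methyl ether A1.
- **In favour:** protection is uniform (methyl only). Rings A and D derive from the same 3,5-dimethoxyphenyl unit, so both ethers could come from one reagent. A1 is one deprotection from the target.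
- **Against:** the ring A ether at B1 must be made by cross-coupling at a phenol with two ortho substituents. The bromine must be placed selectively on one of two similar ortho positions of a ring C phenol inside a dibenzodioxin.
- **Comparison:** the mechanism is as well understood as anything in the chosen plan, and the chosen plan uses the same palladium chemistry in step 5. The difference is timing: there the halogen is positioned unambiguously on a monocyclic precursor. On step economy Alternative 1 is the better plan, because ring A arrives in one arylation instead of four operations, and it is equal in the final deprotection. The chosen plan is the better on the hindered B1–O bond and on furan regiocontrol.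

**Alternative 2:** The cut is three C–C bonds of ring C (C1–C2, C3–C4, C1–C9b).
- **Forward step:** Et3N converts acid chloride A4 to the benzofuranylketene A6, which undergoes [2+2] cycloaddition with di-tert-butoxyethyne A5. On heating the cyclobutenone opens and the ketene carbon closes onto the furan 3-carbon to give dibenzofuranol A3.
- **In favour:** ring C is created fully oxygenated in one operation. The C1 hydroxyl necessarily lies next to C9b and is distinguished from O2 and O3 by being free.
- **Against:** O2 and O3 emerge as identical tert-butyl ethers, whereas the target needs O2 in the dioxin and O3 as a spectator, so a further differentiation is required. A5 is not a catalogue compound and tert-butyl ynol ethers lose isobutene on mild heating. Ring B, the dioxin and the hindered ring A ether remain unsolved.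
- **Comparison:** mechanistically it is the equal of the chosen key step (same sequence of ketene [2+2], 4-electron opening and 6-electron closure). It is the better way of fixing the furan side of ring C without halogen-directed closure. It should be worse on step economy and does not address the B1 ether.

**Alternative 3:** The cut is one C–C bond of ring B, between the hydroxyl carbon and the ethoxy carbon.
- **Forward step:** thermolysis of the squarate-derived 4-(2-ethoxyvinyl)-4-methoxycyclobutenone A8 (racemic) in toluene opens the ring to a dienylketene, whose 6-electron closure and tautomerisation give the penta-oxygenated phenol A7 (Moore-type ring expansion).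
- **In favour:** every ring B oxygen is individually addressed. The free hydroxyl is where the dioxin must close onto the dibenzofuran C1–Br, and the isopropyl ether marks the future ring A oxygen. The hindered aryloxy group is introduced on the squarate rather than on an arene.
- **Against:** it needs a long linear sequence on the four-membered ring. The bromodibenzofuran half is still required, and the B1 ether must still be made after isopropyl removal.
- **Comparison:** it is the better plan if the ring B oxygens must be told apart, and its bromide is a better handle than the chloride for the dioxin closure. On the dioxin closure type it is equal. For ring B itself the chosen plan is shorter, because the symmetry of 10 and 13 makes protecting groups unnecessary. The two ideas are compatible, since A7 could also feed the chosen benzannulation.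

Key step: step 13

Remarks on the chemistry:
- Compounds 1, 6, 9, 15, 20 and 21 are assumed to be purchased.
- The benzannulation product 28 carries five methyl ethers and one ethyl ether (six alkyl ethers; the target has seven hydroxyls), not six methyl ethers.
- 19 is not stored; it is generated from the stable 16 immediately before step 13.
- Dichloroacetylene (step 10) is toxic and explosive; it is only formed and consumed in dilute DMF solution under inert gas.

## Route

**Step 1**
Reactants: 1 5-chlorovanillin (3-chloro-4-hydroxy-5-methoxybenzaldehyde)
Product: 2 2-bromo-3-chloro-4-hydroxy-5-methoxybenzaldehyde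
Conditions: Br2, FeBr3 (cat.), AcOH, 50 °C
Reagents that add atoms: bromine, BrBr
Why: Electrophilic aromatic bromination; of the two free positions the one para to methoxy (next to chlorine) is favoured over the one squeezed between formyl and methoxy, the same orientation as in the second bromination of vanillin.

**Step 2**
Reactants: 2 2-bromo-3-chloro-4-hydroxy-5-methoxybenzaldehyde
Product: 3 2-bromo-3-chloro-5-methoxy-4-(triisopropylsilyloxy)benzaldehyde
Conditions: TIPSCl, imidazole, DMF, 40 °C
Reagents that add atoms: chlorotri(propan-2-yl)silane (TIPSCl), CC(C)[Si](Cl)(C(C)C)C(C)C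
Why: O-Silylation of an acidic phenol; the bulky silyl ether should survive peracid, copper and palladium steps and is removed later by fluoride in the same flask as the ether formation.

**Step 3**
Reactants: 3 2-bromo-3-chloro-5-methoxy-4-(triisopropylsilyloxy)benzaldehyde
Product: 5 2-bromo-3-chloro-5-methoxy-4-(triisopropylsilyloxy)phenol, via aryl formate 4 (not isolated)
Conditions: mCPBA, CH2Cl2, 0 °C → rt; then Et3N, MeOH, rt
Reagents that add atoms: 3-chloroperoxybenzoic acid (mCPBA), OOC(=O)c1cccc(Cl)c1
Why: Dakin-type Baeyer–Villiger oxidation; the para-siloxy aryl group migrates in preference to hydride, and the formate is methanolysed under conditions that leave the silyl ether intact.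

**Step 4**
Reactants: 5 2-bromo-3-chloro-5-methoxy-4-(triisopropylsilyloxy)phenol; 6 (3,5-dimethoxyphenyl)boronic acid
Product: 7 [2-bromo-3-chloro-4-(3,5-dimethoxyphenoxy)-6-methoxyphenoxy]triisopropylsilane
Conditions: Cu(OAc)2, pyridine, 4 Å MS, CH2Cl2, air, rt
Reagents that add atoms: none
Why: Chan–Lam O-arylation; the oxidative copper coupling runs at room temperature and leaves aryl bromide and chloride untouched, and ortho-halophenols are established substrates; air reoxidises the copper.

**Step 5**
Reactants: 7 [2-bromo-3-chloro-4-(3,5-dimethoxyphenoxy)-6-methoxyphenoxy]triisopropylsilane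
Product: 8 [(1-chloro-3,7,9-trimethoxydibenzofuran-2-yl)oxy]triisopropylsilane
Conditions: Pd(OAc)2, PPh3, KOAc, DMA, 120 °C
Reagents that add atoms: none
Why: Intramolecular direct arylation; zerovalent palladium with PPh3 inserts into C–Br but not C–Cl, acetate-assisted metalation takes one of the two equivalent ortho C–H bonds of the symmetric aryloxy ring, and reductive elimination closes the furan so that chlorine ends at C1.

**Step 6**
Reactants: 9 1-fluoro-3,5-dimethoxybenzene
Product: 10 2-fluoro-4,6-dimethoxybenzene-1,3-dicarbaldehyde
Conditions: Cl2CHOMe (excess), TiCl4, CH2Cl2, 0 °C → reflux; H2O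
Reagents that add atoms: dichloromethyl methyl ether, COC(Cl)Cl; water, O
Why: Twofold Rieche formylation; each formyl group should enter ortho to fluorine and ortho/para to the methoxy groups rather than between the two methoxy groups, as in the diformylation of 1,3-dimethoxybenzene.

**Step 7**
Reactants: 8 [(1-chloro-3,7,9-trimethoxydibenzofuran-2-yl)oxy]triisopropylsilane; 10 2-fluoro-4,6-dimethoxybenzene-1,3-dicarbaldehyde
Product: 11 2-[(1-chloro-3,7,9-trimethoxydibenzofuran-2-yl)oxy]-4,6-dimethoxybenzene-1,3-dicarbaldehyde
Conditions: CsF, DMF, rt → 60 °C
Reagents that add atoms: none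
Why: Fluoride-triggered desilylation followed by nucleophilic aromatic substitution; the phenoxide adds to the fluorine-bearing carbon activated by two ortho formyl groups (Meisenheimer intermediate) and the expelled fluoride carries the desilylation on. The symmetry of 10 allows one ether only.

**Step 8**
Reactants: 11 2-[(1-chloro-3,7,9-trimethoxydibenzofuran-2-yl)oxy]-4,6-dimethoxybenzene-1,3-dicarbaldehyde
Product: 13 2-[(1-chloro-3,7,9-trimethoxydibenzofuran-2-yl)oxy]-4,6-dimethoxybenzene-1,3-diol, via bis-formate 12 (not isolated)
Conditions: mCPBA, CH2Cl2, 0 °C → rt; then Et3N, MeOH (degassed), rt, Ar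
Reagents that add atoms: 3-chloroperoxybenzoic acid (mCPBA), OOC(=O)c1cccc(Cl)c1
Why: Double Dakin oxidation; both formyl groups sit on a ring with ortho/para methoxy and ortho aryloxy donors, so aryl migration should be fast, and the formates are cleaved under argon because the diol is air-sensitive.

**Step 9**
Reactants: 13 2-[(1-chloro-3,7,9-trimethoxydibenzofuran-2-yl)oxy]-4,6-dimethoxybenzene-1,3-diol
Product: 14 pentacyclic ring B phenol (dioxin closed between B5–O and dibenzofuran C1; free OH at B1; OMe at B2, B4, C3, C7, C9)
Conditions: CuI, N,N'-bis(2-phenylphenyl)oxalamide, K3PO4, DMF, 120 °C, Ar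
Reagents that add atoms: none
Why: Intramolecular Ullmann-type etherification of an aryl chloride with an oxalamide-ligated copper catalyst, closing the six-membered dioxin. The two hydroxyls are equivalent, so either gives 14 and the other remains as the B1 phenol.

**Step 10**
Reactants: 14 pentacyclic ring B phenol; 15 trichloroethylene
Product: 16 (E)-1,2-dichlorovinyl ether of 14
Conditions: K2CO3, DMF, 70 °C
Reagents that add atoms: none
Why: Base converts trichloroethylene to dichloroacetylene in situ, and anti addition of the phenoxide gives the (E)-dichlorovinyl ether; the linear electrophile is indifferent to the two ortho substituents at B1.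

**Step 11**
Reactants: 16 (E)-1,2-dichlorovinyl ether of 14
Product: 19 ethynyl ether of 14, via chloroethynyl ether 17 (not isolated), via lithium acetylide 18 (not isolated)
Conditions: n-BuLi (2.2 equiv), THF, −78 → −40 °C; then MeOH, −78 °C
Reagents that add atoms: none
Why: Deprotonation and loss of LiCl give the chloroalkyne, chlorine–lithium exchange gives the lithium acetylide, and cold protonation gives the terminal ynol ether; at −78 °C the aryl C–H bonds between methoxy groups should not be metalated. 19 is used crude at once.

**Step 12**
Reactants: 20 ethoxyacetylene; 21 acetyl chloride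
Product: 23 3-ethoxycyclobut-2-en-1-one, via ketene 22 (not isolated)
Conditions: Et3N, Et2O, 0 °C → rt (slow addition of 21 to 20 and Et3N)
Reagents that add atoms: none
Why: Dehydrochlorination gives ketene, which undergoes [2+2] cycloaddition with the electron-rich alkyne; the nucleophilic terminal carbon bonds to the ketene carbonyl carbon, so ethoxy ends at C3. The same in situ ketene method converts vinyl ethers to 3-alkoxycyclobutanones.

**Step 13**
Reactants: 19 ethynyl ether of 14; 23 3-ethoxycyclobut-2-en-1-one
Product: 28 3-ethoxy-5-hydroxyphenyl ether of the pentamethoxy pentacycle, via vinylketene 24 (not isolated), via vinylcyclobutenone 25 (not isolated), via dienylketene 26 (not isolated), via cyclohexadienone 27 (not isolated)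
Conditions: PhMe, 80 → 110 °C (sealed tube), 23 in excess; then K2CO3, MeOH, rt
Reagents that add atoms: none
Why: Danheiser benzannulation: heating opens 23 by 4-electron electrocyclic ring opening to vinylketene 24, which adds to the triple bond of 19 in a [2+2] cycloaddition to give 25. 25 opens again to dienylketene 26, a 6-electron electrocyclisation joins the ketene carbon to the terminal methylene to give 27, and tautomerisation gives phenol 28. The closest known reaction type is the benzannulation of cyclobutenones with alkoxy- and siloxyalkynes to resorcinol monoethers. Ring A is therefore closed by a thermal disrotatory 6-electron electrocyclisation, and three C–C bonds form (two in the cycloaddition, one in the electrocyclisation). No stereocentre is created; the one in 25 disappears on ring opening. The selectivity needed is the orientation of the [2+2] step: the aryloxy oxygen polarises the alkyne so that its terminal carbon bonds to the ketene carbonyl carbon, which puts the aryloxy group meta to the new hydroxyl, and the cyclobutenone fixes ethoxy meta to both. All bond formation occurs at sp carbons two and three atoms from B1, so the flanking methoxy and dioxin oxygen do not interfere. Excess 23 offsets vinylketene dimerisation, and the carbonate/methanol treatment cleaves any ester formed from 28 and the vinylketene.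

**Step 14**
Reactants: 28 3-ethoxy-5-hydroxyphenyl ether of the pentamethoxy pentacycle
Product: 29 target heptaphenol CNP0256302.0
Conditions: BBr3, CH2Cl2, −78 °C → rt; then H2O, work-up under Ar
Reagents that add atoms: none
Why: Lewis acid-mediated dealkylation: bromide attacks the methyl and ethyl carbons of the boron-complexed ethers, whereas the diaryl ether, dioxin and furan oxygens offer only sp2 carbons and should survive. The air-sensitive polyphenol is isolated under argon.

## Compound list

1 | 5-chlorovanillin (3-chloro-4-hydroxy-5-methoxybenzaldehyde) | COc1cc(C=O)cc(Cl)c1O | starting material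
2 | 2-bromo-3-chloro-4-hydroxy-5-methoxybenzaldehyde | COc1cc(C=O)c(Br)c(Cl)c1O | intermediate
3 | 2-bromo-3-chloro-5-methoxy-4-(triisopropylsilyloxy)benzaldehyde | COc1cc(C=O)c(Br)c(Cl)c1O[Si](C(C)C)(C(C)C)C(C)C | intermediate
4 | 2-bromo-3-chloro-5-methoxy-4-(triisopropylsilyloxy)phenyl formate | COc1cc(OC=O)c(Br)c(Cl)c1O[Si](C(C)C)(C(C)C)C(C)C | intermediate
5 | 2-bromo-3-chloro-5-methoxy-4-(triisopropylsilyloxy)phenol | COc1cc(O)c(Br)c(Cl)c1O[Si](C(C)C)(C(C)C)C(C)C | intermediate
6 | (3,5-dimethoxyphenyl)boronic acid | COc1cc(OC)cc(B(O)O)c1 | starting material
7 | [2-bromo-3-chloro-4-(3,5-dimethoxyphenoxy)-6-methoxyphenoxy]triisopropylsilane | COc1cc(Oc2cc(OC)cc(OC)c2)c(Br)c(Cl)c1O[Si](C(C)C)(C(C)C)C(C)C | intermediate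
8 | [(1-chloro-3,7,9-trimethoxydibenzofuran-2-yl)oxy]triisopropylsilane | COc1cc2oc3cc(OC)cc(OC)c3c2c(Cl)c1O[Si](C(C)C)(C(C)C)C(C)C | intermediate
9 | 1-fluoro-3,5-dimethoxybenzene | COc1cc(F)cc(OC)c1 | starting material
10 | 2-fluoro-4,6-dimethoxybenzene-1,3-dicarbaldehyde | COc1cc(OC)c(C=O)c(F)c1C=O | intermediate
11 | 2-[(1-chloro-3,7,9-trimethoxydibenzofuran-2-yl)oxy]-4,6-dimethoxybenzene-1,3-dicarbaldehyde | COc1cc2oc3cc(OC)cc(OC)c3c2c(Cl)c1Oc1c(C=O)c(OC)cc(OC)c1C=O | intermediate
12 | bis-formate of 13 | COc1cc2oc3cc(OC)cc(OC)c3c2c(Cl)c1Oc1c(OC=O)c(OC)cc(OC)c1OC=O | intermediate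
13 | 2-[(1-chloro-3,7,9-trimethoxydibenzofuran-2-yl)oxy]-4,6-dimethoxybenzene-1,3-diol | COc1cc2oc3cc(OC)cc(OC)c3c2c(Cl)c1Oc1c(O)c(OC)cc(OC)c1O | intermediate
14 | pentacyclic ring B phenol (free OH at B1; OMe at B2, B4, C3, C7, C9) | Oc1c(OC)cc(OC)c2c1Oc1c(OC)cc3oc4cc(OC)cc(OC)c4c3c1O2 | intermediate
15 | trichloroethylene | ClC=C(Cl)Cl | starting material
16 | (E)-1,2-dichlorovinyl ether of 14 | Cl/C=C(/Cl)Oc1c(OC)cc(OC)c2c1Oc1c(OC)cc3oc4cc(OC)cc(OC)c4c3c1O2 | intermediate
17 | chloroethynyl ether of 14 | ClC#COc1c(OC)cc(OC)c2c1Oc1c(OC)cc3oc4cc(OC)cc(OC)c4c3c1O2 | intermediate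
18 | lithium acetylide of 19 | [Li]C#COc1c(OC)cc(OC)c2c1Oc1c(OC)cc3oc4cc(OC)cc(OC)c4c3c1O2 | intermediate
19 | ethynyl ether of 14 | C#COc1c(OC)cc(OC)c2c1Oc1c(OC)cc3oc4cc(OC)cc(OC)c4c3c1O2 | intermediate
20 | ethoxyacetylene | CCOC#C | starting material
21 | acetyl chloride | CC(Cl)=O | starting material
22 | ketene | C=C=O | intermediate
23 | 3-ethoxycyclobut-2-en-1-one | CCOC1=CC(=O)C1 | intermediate
24 | 3-ethoxybuta-1,3-dien-1-one (vinylketene) | C=C(OCC)C=C=O | intermediate
25 | 3-aryloxy-4-(1-ethoxyethenyl)cyclobut-2-en-1-one (racemic; aryl = pentacycle of 14) | C=C(OCC)C1C(=O)C=C1Oc1c(OC)cc(OC)c2c1Oc1c(OC)cc3oc4cc(OC)cc(OC)c4c3c1O2 | intermediate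
26 | 3-aryloxy-5-ethoxyhexa-1,3,5-trien-1-one (ketene carbon and ethoxyvinyl group cis) | O=C=C/C(Oc1c(OC)cc(OC)c2c1Oc1c(OC)cc3oc4cc(OC)cc(OC)c4c3c1O2)=C\C(OCC)=C | intermediate
27 | 3-aryloxy-5-ethoxycyclohexa-2,4-dien-1-one | CCOC1=CC(Oc2c(OC)cc(OC)c3c2Oc2c(OC)cc4oc5cc(OC)cc(OC)c5c4c2O3)=CC(=O)C1 | intermediate
28 | 3-ethoxy-5-hydroxyphenyl ether of the pentamethoxy pentacycle | CCOc1cc(O)cc(Oc2c(OC)cc(OC)c3c2Oc2c(OC)cc4oc5cc(OC)cc(OC)c5c4c2O3)c1 | intermediate
29 | CNP0256302.0 (heptaphenol) | Oc1cc(O)cc(Oc2c(O)cc(O)c3c2Oc2c(O)cc4oc5cc(O)cc(O)c5c4c2O3)c1 | target

## Step count and least certain steps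

Total: 14 steps. Longest linear sequence: 12 steps (steps 1–5, 7–11, 13, 14); steps 6 and 12 are side branches.

**Step 13 (key step).** The push–pull cyclobutenone 23 may open only slowly, while the aryl ynol ether 19 decays thermally in the meantime (hydration, oligomerisation, addition of the product phenol across the triple bond); the vinylketene may also dimerise. Fallback: from 14, Chan–Lam O-arylation with 6 (Cu(OAc)2, pyridine, CH2Cl2, air; ortho-disubstituted phenols are tolerated) gives the hepta-O-methyl ether F1, and BBr3 then gives 29 directly.

**Step 7.** The ether has four ortho substituents, so substitution may be slow, and the phenoxide or fluoride may add reversibly to the formyl groups and stall the reaction. Fallback: from 8, TBAF gives 1-chloro-3,7,9-trimethoxydibenzofuran-2-ol F2. Separately, 1-bromo-3,5-dimethoxybenzene is formylated (POCl3/DMF) to 2-bromo-4,6-dimethoxybenzaldehyde F3 and again (Cl2CHOMe/TiCl4) to 2-bromo-4,6-dimethoxybenzene-1,3-dicarbaldehyde F4. Copper-catalysed coupling of F2 with F4 (CuI, picolinic acid, K3PO4, DMSO, 90 °C), assisted by the ortho carbonyl groups, returns to the route at 11.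

**Step 9.** Monovalent copper may activate the hindered, electron-rich C–Cl bond only sluggishly, which would allow oxidation of the electron-rich diol or intermolecular etherification to compete. Fallback: from 13, Miyaura borylation of the C–Cl bond (Pd(OAc)2, XPhos, bis(pinacolato)diboron, KOAc, dioxane, 100 °C) gives the pinacol boronate F5. Intramolecular Chan–Lam etherification (Cu(OAc)2, pyridine, 4 Å MS, Ar) then closes the dioxin and returns to 14.

**Step 6.** The second formylation may enter between the two methoxy groups, or the reaction may stop at the mono-aldehyde once the ring is deactivated. Fallback: from 9, Vilsmeier formylation gives 2-fluoro-4,6-dimethoxybenzaldehyde F6, and ethylene glycol/TsOH gives the dioxolane F7. Fluorine-directed ortho-lithiation (LDA, THF, −78 °C; DMF) gives 3-(1,3-dioxolan-2-yl)-2-fluoro-4,6-dimethoxybenzaldehyde F8, and aqueous HCl returns to 10.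

**Step 12.** Ketene generation from acetyl chloride and Et3N may be inefficient (acylammonium formation and ketene oligomerisation compete with trapping), and the volatile, sensitive cyclobutenone may be lost on isolation. Fallback: from 20, cycloaddition with dichloroketene (Cl3CCOCl, activated Zn dust, Et2O) gives 4,4-dichloro-3-ethoxycyclobut-2-en-1-one F9, and reductive dechlorination (Zn, AcOH, TMEDA, EtOH) returns to 23.

## Further compounds

F1 | step 13 | hepta-O-methyl ether of the target | COc1cc(OC)cc(Oc2c(OC)cc(OC)c3c2Oc2c(OC)cc4oc5cc(OC)cc(OC)c5c4c2O3)c1
F2 | step 7 | 1-chloro-3,7,9-trimethoxydibenzofuran-2-ol | COc1cc2oc3cc(OC)cc(OC)c3c2c(Cl)c1O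
F3 | step 7 | 2-bromo-4,6-dimethoxybenzaldehyde | COc1cc(OC)c(C=O)c(Br)c1
F4 | step 7 | 2-bromo-4,6-dimethoxybenzene-1,3-dicarbaldehyde | COc1cc(OC)c(C=O)c(Br)c1C=O
F5 | step 9 | 4,6-dimethoxy-2-{[3,7,9-trimethoxy-1-(4,4,5,5-tetramethyl-1,3,2-dioxaborolan-2-yl)dibenzofuran-2-yl]oxy}benzene-1,3-diol | COc1cc2oc3cc(OC)cc(OC)c3c2c(B2OC(C)(C)C(C)(C)O2)c1Oc1c(O)c(OC)cc(OC)c1O
F6 | step 6 | 2-fluoro-4,6-dimethoxybenzaldehyde | COc1cc(OC)c(C=O)c(F)c1
F7 | step 6 | 2-(2-fluoro-4,6-dimethoxyphenyl)-1,3-dioxolane | COc1cc(OC)c(C2OCCO2)c(F)c1
F8 | step 6 | 3-(1,3-dioxolan-2-yl)-2-fluoro-4,6-dimethoxybenzaldehyde | COc1cc(OC)c(C2OCCO2)c(F)c1C=O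
F9 | step 12 | 4,4-dichloro-3-ethoxycyclobut-2-en-1-one | CCOC1=CC(=O)C1(Cl)Cl
A1 | alternative 1 | hepta-O-methyl ether of the target | COc1cc(OC)cc(Oc2c(OC)cc(OC)c3c2Oc2c(OC)cc4oc5cc(OC)cc(OC)c5c4c2O3)c1
A2 | alternative 1 | ring C bromide: dibenzodioxin carrying the ring A ether, with Br and a 3,5-dimethoxyphenoxy group on adjacent ring C carbons | COc1cc(OC)cc(Oc2c(OC)cc(OC)c3c2Oc2c(OC)cc(Oc4cc(OC)cc(OC)c4)c(Br)c2O3)c1
A3 | alternative 2 | 2,3-di-tert-butoxy-7,9-dimethoxydibenzofuran-1-ol | COc1cc(OC)c2c(c1)oc1cc(OC(C)(C)C)c(OC(C)(C)C)c(O)c12
A4 | alternative 2 | (4,6-dimethoxy-1-benzofuran-2-yl)acetyl chloride | COc1cc(OC)c2cc(CC(Cl)=O)oc2c1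
A5 | alternative 2 | di-tert-butoxyethyne | CC(C)(C)OC#COC(C)(C)C
A6 | alternative 2 | (4,6-dimethoxy-1-benzofuran-2-yl)ketene | COc1cc(OC)c2cc(C=C=O)oc2c1
A7 | alternative 3 | ring B phenol with ethoxy, methoxy, isopropoxy and (1-bromo-3,7,9-trimethoxydibenzofuran-2-yl)oxy groups | CCOc1cc(OC)c(OC(C)C)c(Oc2c(OC)cc3oc4cc(OC)cc(OC)c4c3c2Br)c1O
A8 | alternative 3 | 2-[(1-bromo-3,7,9-trimethoxydibenzofuran-2-yl)oxy]-4-[(Z)-2-ethoxyethenyl]-4-methoxy-3-(propan-2-yloxy)cyclobut-2-en-1-one (racemic) | CCO/C=C\C1(OC)C(OC(C)C)=C(Oc2c(OC)cc3oc4cc(OC)cc(OC)c4c3c2Br)C1=O
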